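The readings were generated by integration with constants of no real substance; the scatter is artificial.

Monday's run gave me the rule for what stands in alder at the end.

| setting | Sunday's | Monday's | birch | alder | larch |
|---|---|---|---|---|---|
| starting complex | 1 M | 1 M | 1.0 M | 1.0 M | 1.0 M |
| incoming ligand | 0.78 M | 1.9 M | 1.00 M | 2.50 M | 3.00 M |
| remark | run made earlier | run made earlier |  |  |  |
| time |  |  | 2.5 h | 2.5 h | 2.5 h |

| run | time / min | complex with two exchanged / % | starting complex / % |
|---|---|---|---|
| Sunday's | 6.00 | 0 | 92 |
| Sunday's | 12.0 | 2 | 80 |
| Sunday's | 20.0 | 3 | 74 |
| Sunday's | 40.0 | 6 | 63 |
| Sunday's | 80.0 | 6 | 47 |
| Monday's | 6.00 | 4 | 77 |
| Monday's | 12.0 | 10 | 61 |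
| Monday's | 20.0 | 13 | 48 |
| Monday's | 40.0 | 15 | 28 |
| Monday's | 80.0 | 12 | 10 |

(scatter of a reading: 1.5 percentage points)

* which of these holds the largest part of the starting complex at the end of birch (complex with one exchanged / complex with two exchanged / starting complex / complex with three exchanged)
* which of these holds the largest part of the starting complex at the end of alder (complex with one exchanged / complex with two exchanged / starting complex / complex with three exchanged)
* which of these holds the largest part of the starting complex at the end of larch (complex with one exchanged / complex with two exchanged / starting complex / complex with three exchanged)
* final complex with two exchanged in alder, as a percentage of the starting complex charged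



I compared two rates: that at which complex with two exchanged is made and that at which it is used up. I assumed both were first order in incoming ligand and that making followed [starting complex], so ligand cancels from their ratio, and I froze what remained. At the top of a curve the two rates are equal. Monday's readings top near 40.0 min, so [starting complex]/[complex with two exchanged] there, the balance ratio, read 1.87. Dividing [starting complex] by it gives the balance level, and on that assumption complex with two exchanged above that level falls. Sunday's last reading gave 7.83 at 0.78 M of ligand, higher than Monday's reading, so ligand did not cancel between these two runs, and I kept the ratio only as a rough reading from Monday's run.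

Monday's late fall of [starting complex] gave a pseudo-first-order constant of 0.0257 /min. Held over 2.5 h, it gave me an estimate of 2.10% left in alder, so my rough balance level there was 1.13%. I therefore expected alder to end on a falling tail, above that level.

The forecast named complex with one exchanged for birch, complex with three exchanged for alder and complex with three exchanged for larch, with 6% (3% to 13%) for complex with two exchanged in alder, which it called “a low-level intermediate”. That value lies above my level.

Alder gave 5.06%, within that range, and complex with three exchanged led there and in larch, but starting complex led birch.

    starting complex + incoming ligand → leaving ligand + complex with one exchanged (k = 4.00 × 10⁻⁴ /M/s)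
    complex with one exchanged + incoming ligand → leaving ligand + complex with two exchanged (k = 0.00110 /M/s)
    complex with two exchanged + incoming ligand → leaving ligand + complex with three exchanged (k = 3.00 × 10⁻⁴ /M/s)
    leaving ligand + starting complex → side product A (k = 3.10 × 10⁻⁵ /M/s)
    complex with one exchanged → side product B (k = 0.00220 /s)

At 2.50 h in alder, making over using stood at 0.108; the balance ratio on alder's final amounts gives 0.137.

The neighbour charged with 0.25 M of starting complex ended with 0.0501% of it, a balance level of 0.0269%. Its complex with two exchanged stood higher, at 0.714%.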